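**Retrosynthetic overview**
1. Target 34 ⇐ allylic C4–H oxidation of triangelate 33 ⇐ triol 30 + three angelic acid units (mixed-anhydride esterification).
2. Triol 30 ⇐ reductive opening of cage δ-lactone 28; the cycloheptane (C1–C2 bond) is closed last by a lactone-enolate aldol onto the cyclobutanone of 25, then Barton–McCombie deoxygenation.
3. Ketone 25 ⇐ intramolecular vinylketene–alkene [2+2] of dienoic acid 22, which forms the cyclobutane and the cyclohexene together.
4. Acid 22 ⇐ sp3–sp2 Negishi union of the two halves: West iodide 7 (C2, C4–C7, C13) and East lactone vinyl iodide 19 (C1, C3, C8–C12, C14, C15).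
5. 7 ⇐ but-3-yn-1-ol; 19 ⇐ methyl acetoacetate + propargyl alcohol (vinylogous aldol, anti-reduction, lactonisation). Ring order: temporary δ-lactone → cyclobutane + cyclohexene → cycloheptane.

Assumption: carbons are labelled C1–C15 in the order of the target SMILES (C15 = OCH2; C1 = quaternary C bearing it; C2/C3/C7/C8 = cyclobutane; C4 = C=O; C5=C6; C9, C11 = CH–O; C10 = CH2; methyls C12 on C8, C13 on C6, C14 on C1); compounds 16–25 are carried as epimer mixtures at C1, which is fixed in step 17.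

**Step 1**
Reactants: 1 but-3-yn-1-ol
Product: 2 tert-butyl(but-3-yn-1-yloxy)dimethylsilane
Conditions: TBSCl, imidazole, CH2Cl2, 0 °C→rt
Reagents that add atoms: tert-butyldimethylsilyl chloride, CC(C)(C)[Si](C)(C)Cl
Why: Standard silyl protection so the alkyne C–H can be metallated in step 2.

**Step 2**
Reactants: 2 tert-butyl(but-3-yn-1-yloxy)dimethylsilane
Product: 4 methyl 5-[(tert-butyldimethylsilyl)oxy]pent-2-ynoate, via lithium acetylide 3 (not isolated)
Conditions: n-BuLi, THF, −78 °C; ClCO2Me, −78 °C→0 °C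
Reagents that add atoms: methyl chloroformate, COC(=O)Cl
Why: Acetylide C-acylation installs the carboxyl carbon that becomes C2.

**Step 3**
Reactants: 4 methyl 5-[(tert-butyldimethylsilyl)oxy]pent-2-ynoate
Product: 5 methyl (2Z)-5-[(tert-butyldimethylsilyl)oxy]-3-methylpent-2-enoate
Conditions: Me2CuLi (MeLi, CuI), THF, −78 °C; MeOH quench at −78 °C
Reagents that add atoms: lithium dimethylcuprate, [Li+].C[Cu-]C
Why: Syn-carbocupration of the ynoate with cold protonation puts the new methyl (C13) trans to the ester, giving the 2Z enoate with the chain cis to the carboxyl.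

**Step 4**
Reactants: 5 methyl (2Z)-5-[(tert-butyldimethylsilyl)oxy]-3-methylpent-2-enoate
Product: 6 methyl (2Z)-5-bromo-3-methylpent-2-enoate
Conditions: Ph3PBr2, CH2Cl2, rt
Reagents that add atoms: dibromotriphenylphosphorane, BrP(Br)(c1ccccc1)(c1ccccc1)c1ccccc1
Why: Direct silyl ether → bromide conversion avoids the free Z-hydroxy ester, which would lactonise.

**Step 5**
Reactants: 6 methyl (2Z)-5-bromo-3-methylpent-2-enoate
Product: 7 methyl (2Z)-5-iodo-3-methylpent-2-enoate
Conditions: NaI, acetone, rt, dark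
Reagents that add atoms: sodium iodide, [Na+].[I-]
Why: Finkelstein exchange gives the primary iodide needed for zinc insertion.

**Step 6**
Reactants: 8 methyl acetoacetate
Product: 9 methyl 2-methyl-3-oxobutanoate
Conditions: K2CO3, MeI, acetone, reflux
Reagents that add atoms: iodomethane, CI
Why: C-alkylation of the β-keto ester introduces C14.

**Step 7**
Reactants: 9 methyl 2-methyl-3-oxobutanoate
Product: 10 1-methoxy-2-methyl-1,3-bis(trimethylsilyloxy)buta-1,3-diene
Conditions: TMSOTf (2.2 equiv), Et3N, Et2O, 0 °C→rt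
Reagents that add atoms: trimethylsilyl trifluoromethanesulfonate, C[Si](C)(C)OS(=O)(=O)C(F)(F)F
Why: Double O-silylation gives the Chan-type bis-silyl dienolate, nucleophilic at its terminal CH2 (C10).

**Step 8**
Reactants: 11 prop-2-yn-1-ol
Product: 13 (2E)-3-iodo-2-methylprop-2-en-1-ol, via alkenylalane 12 (not isolated)
Conditions: Me3Al, Cp2ZrCl2 (cat.), CH2Cl2, 0 °C→rt; I2, THF, −30 °C
Reagents that add atoms: trimethylaluminium, C[Al](C)C; iodine, II
Why: Negishi Zr-catalysed syn-carboalumination then iodinolysis with retention gives the E-vinyl iodide (C3, C8, C12).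

**Step 9**
Reactants: 13 (2E)-3-iodo-2-methylprop-2-en-1-ol
Product: 14 (2E)-3-iodo-2-methylprop-2-enal
Conditions: MnO2, CH2Cl2, rt
Reagents that add atoms: none
Why: Chemoselective allylic alcohol oxidation without E/Z erosion.

**Step 10**
Reactants: 10 1-methoxy-2-methyl-1,3-bis(trimethylsilyloxy)buta-1,3-diene; 14 (2E)-3-iodo-2-methylprop-2-enal
Product: 16 methyl (5R,6E)-5-hydroxy-7-iodo-2,6-dimethyl-3-oxohept-6-enoate (C-2 epimers), via bis-silylated aldol adduct 15 (not isolated)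
Conditions: Ti(OiPr)4/(R)-BINOL (20 mol %), 4 Å MS, THF, −78 °C→rt; then TFA, THF–H2O, 0 °C
Reagents that add atoms: none
Why: Catalytic asymmetric vinylogous Mukaiyama aldol; the Ti–BINOL catalyst sets C9 (the R sense with (R)-BINOL is assigned by analogy with simple aldehydes).

**Step 11**
Reactants: 16 methyl (5R,6E)-5-hydroxy-7-iodo-2,6-dimethyl-3-oxohept-6-enoate
Product: 17 methyl (3R,5R,6E)-3,5-dihydroxy-7-iodo-2,6-dimethylhept-6-enoate (anti-diol; C-2 epimers)
Conditions: Me4NBH(OAc)3, MeCN/AcOH, −30 °C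
Reagents that add atoms: none
Why: Evans–Saksena reduction delivers hydride intramolecularly from the C9-alkoxyborohydride, giving the 1,3-anti diol and setting C11.

**Step 12**
Reactants: 17 methyl (3R,5R,6E)-3,5-dihydroxy-7-iodo-2,6-dimethylhept-6-enoate
Product: 18 (4R,6R)-4-hydroxy-6-[(1E)-1-iodoprop-1-en-2-yl]-3-methyloxan-2-one (4,6-cis; C-3 epimers)
Conditions: PPTS (cat.), benzene, 70 °C
Reagents that add atoms: none
Why: Acid-catalysed δ-lactonisation of the 5-hydroxy ester ties O9 to C15.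

**Step 13**
Reactants: 18 (4R,6R)-4-hydroxy-6-[(1E)-1-iodoprop-1-en-2-yl]-3-methyloxan-2-one
Product: 19 (4R,6R)-6-[(1E)-1-iodoprop-1-en-2-yl]-3-methyl-4-(triethylsilyloxy)oxan-2-one
Conditions: TESCl, imidazole, DMF, rt
Reagents that add atoms: chlorotriethylsilane, CC[Si](Cl)(CC)CC
Why: Silyl protection of O11 against the ketene and the later enolate chemistry.

**Step 14**
Reactants: 7 methyl (2Z)-5-iodo-3-methylpent-2-enoate; 19 (4R,6R)-6-[(1E)-1-iodoprop-1-en-2-yl]-3-methyl-4-(triethylsilyloxy)oxan-2-one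
Product: 21 methyl (2Z,6E)-3-methyl-7-[(2R,4R)-5-methyl-6-oxo-4-(triethylsilyloxy)oxan-2-yl]octa-2,6-dienoate, via alkylzinc iodide 20 (not isolated)
Conditions: 7, activated Zn, DMA, 40 °C; then 19, Pd2(dba)3 (2.5 mol %), P(o-tol)3, THF/DMA, rt
Reagents that add atoms: none
Why: Negishi sp3–sp2 coupling joins the two halves at C4–C3 with retention of the E-olefin; the alkylzinc tolerates ester, lactone and silyl ether.

**Step 15**
Reactants: 21 methyl (2Z,6E)-3-methyl-7-[(2R,4R)-5-methyl-6-oxo-4-(triethylsilyloxy)oxan-2-yl]octa-2,6-dienoate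
Product: 22 (2Z,6E)-3-methyl-7-[(2R,4R)-5-methyl-6-oxo-4-(triethylsilyloxy)oxan-2-yl]octa-2,6-dienoic acid
Conditions: Me3SnOH, ClCH2CH2Cl, 80 °C; cold 0.1 M HCl wash (re-closes any opened δ-lactone)
Reagents that add atoms: trimethyltin hydroxide, C[Sn](C)(C)O
Why: Neutral tin-hydroxide ester cleavage frees the acid without touching the TES ether or the E/Z olefins.

**Step 16**
Reactants: 22 (2Z,6E)-3-methyl-7-[(2R,4R)-5-methyl-6-oxo-4-(triethylsilyloxy)oxan-2-yl]octa-2,6-dienoic acid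
Product: 25 (1R,5S,7S)-2,7-dimethyl-7-[(2R,4R)-5-methyl-6-oxo-4-(triethylsilyloxy)oxan-2-yl]bicyclo[3.1.1]hept-2-en-6-one, via acid chloride 23 (not isolated), via vinylketene 24 (not isolated)
Conditions: Me2C=C(Cl)NMe2, CH2Cl2, 0 °C; then slow addition to Et3N, toluene, reflux, high dilution
Reagents that add atoms: none
Why: Intramolecular vinylketene–alkene [2+2] (the chrysanthenone-type cyclisation): the E-olefin puts C12 syn to the new cyclohexene bridge, and the ketene is expected to add anti to the C9–O bond (Felkin-type, C9–H eclipsing the vinylic methyl), setting C3, C7 and C8; this face selectivity is not secured, and the minor face isomer is removed by chromatography.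

**Step 17**
Reactants: 25 (1R,5S,7S)-2,7-dimethyl-7-[(2R,4R)-5-methyl-6-oxo-4-(triethylsilyloxy)oxan-2-yl]bicyclo[3.1.1]hept-2-en-6-one
Product: 27 cage O-phenyl thionocarbonate (C1–C2 bond formed; C2–OC(S)OPh; C15(=O)–O9 δ-lactone; 11-OTES), via lithium aldolate 26 (not isolated)
Conditions: LiHMDS, THF, −78 °C; then PhOC(S)Cl, −78→0 °C
Reagents that add atoms: O-phenyl chlorothionoformate, S=C(Cl)Oc1ccccc1
Why: Intramolecular aldol of the lactone enolate onto the strained, non-enolisable cyclobutanone closes the cycloheptane; the bridging lactone forces C15 cis to O9 and so fixes quaternary C1, and in-situ thioacylation blocks retro-aldol.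

**Step 18**
Reactants: 27 cage O-phenyl thionocarbonate
Product: 28 cage δ-lactone (C2–H; 11-OTES; C4 = CH2; C5=C6)
Conditions: Bu3SnH, AIBN (cat.), toluene, 110 °C
Reagents that add atoms: none
Why: Barton–McCombie deoxygenation; the tertiary cyclobutyl radical at the bridgehead can accept H in only one configuration (C2), and no β-hydrogen is available for thermal elimination.

**Step 19**
Reactants: 28 cage δ-lactone
Product: 29 11-O-TES 9,15-diol (tricyclic core, C4 = CH2)
Conditions: LiAlH4, THF, 0 °C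
Reagents that add atoms: none
Why: Hydride reduction of the lactone releases the C15 primary and C9 secondary alcohols; the silyl ether and olefin survive.

**Step 20**
Reactants: 29 11-O-TES 9,15-diol
Product: 30 9,11,15-triol (4-deoxo triol of the target core)
Conditions: TBAF, THF, rt
Reagents that add atoms: none
Why: Fluoride desilylation under non-acidic conditions protects the acid-sensitive pinene-type cyclobutane.

**Step 21**
Reactants: 31 angelic acid [(2Z)-2-methylbut-2-enoic acid]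
Product: 32 (2Z)-2-methylbut-2-enoic 2,4,6-trichlorobenzoic anhydride
Conditions: 2,4,6-Cl3C6H2COCl, Et3N, toluene, rt
Reagents that add atoms: 2,4,6-trichlorobenzoyl chloride, O=C(Cl)c1c(Cl)cc(Cl)cc1Cl
Why: Yamaguchi-type mixed anhydride activates angelic acid without Z→E isomerisation.

**Step 22**
Reactants: 30 9,11,15-triol; 32 (2Z)-2-methylbut-2-enoic 2,4,6-trichlorobenzoic anhydride
Product: 33 9,11,15-tri-O-angeloyl-4-deoxo compound
Conditions: 32 (6 equiv), toluene, 80 °C, no DMAP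
Reagents that add atoms: none
Why: Thermal acylation by the mixed anhydride at its unhindered angeloyl carbonyl esterifies all three hydroxyls while avoiding the nucleophilic catalysis that causes tiglate formation.

**Step 23**
Reactants: 33 9,11,15-tri-O-angeloyl-4-deoxo compound
Product: 34 target CNP0266467.1
Conditions: CrO3, 3,5-dimethylpyrazole, CH2Cl2, −20 °C
Reagents that add atoms: chromium trioxide, O=[Cr](=O)=O
Why: Allylic oxidation of the ring CH2 (C4) next to the trisubstituted olefin, as in α-pinene → verbenone; the bridgehead C7–H and the electron-poor angelates are inert.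

**Compound list**
1 | but-3-yn-1-ol | C#CCCO | starting material
2 | tert-butyl(but-3-yn-1-yloxy)dimethylsilane | C#CCCO[Si](C)(C)C(C)(C)C | intermediate
3 | lithium 4-[(tert-butyldimethylsilyl)oxy]but-1-yn-1-ide | [Li]C#CCCO[Si](C)(C)C(C)(C)C | intermediate
4 | methyl 5-[(tert-butyldimethylsilyl)oxy]pent-2-ynoate | COC(=O)C#CCCO[Si](C)(C)C(C)(C)C | intermediate
5 | methyl (2Z)-5-[(tert-butyldimethylsilyl)oxy]-3-methylpent-2-enoate | COC(=O)/C=C(C)\CCO[Si](C)(C)C(C)(C)C | intermediate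
6 | methyl (2Z)-5-bromo-3-methylpent-2-enoate | COC(=O)/C=C(C)\CCBr | intermediate
7 | methyl (2Z)-5-iodo-3-methylpent-2-enoate | COC(=O)/C=C(C)\CCI | intermediate
8 | methyl acetoacetate | COC(=O)CC(C)=O | starting material
9 | methyl 2-methyl-3-oxobutanoate (racemic) | COC(=O)C(C)C(C)=O | intermediate
10 | 1-methoxy-2-methyl-1,3-bis(trimethylsilyloxy)buta-1,3-diene | COC(O[Si](C)(C)C)=C(C)C(=C)O[Si](C)(C)C | intermediate
11 | prop-2-yn-1-ol | C#CCO | starting material
12 | (E)-alkenylalane, dimethylaluminium alkoxide of (2E)-3-(dimethylalumanyl)-2-methylprop-2-en-1-ol | C[Al](C)OC/C(C)=C/[Al](C)C | intermediate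
13 | (2E)-3-iodo-2-methylprop-2-en-1-ol | OC/C(C)=C/I | intermediate
14 | (2E)-3-iodo-2-methylprop-2-enal | O=C/C(C)=C/I | intermediate
15 | bis-silylated aldol adduct, methyl (5R,6E)-7-iodo-2,6-dimethyl-3,5-bis(trimethylsilyloxy)hepta-2,6-dienoate | COC(=O)C(C)=C(O[Si](C)(C)C)C[C@@H](O[Si](C)(C)C)/C(C)=C/I | intermediate
16 | methyl (5R,6E)-5-hydroxy-7-iodo-2,6-dimethyl-3-oxohept-6-enoate (C-2 epimers) | COC(=O)C(C)C(=O)C[C@@H](O)/C(C)=C/I | intermediate
17 | methyl (3R,5R,6E)-3,5-dihydroxy-7-iodo-2,6-dimethylhept-6-enoate (anti-diol, C-2 epimers) | COC(=O)C(C)[C@H](O)C[C@@H](O)/C(C)=C/I | intermediate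
18 | (4R,6R)-4-hydroxy-6-[(1E)-1-iodoprop-1-en-2-yl]-3-methyloxan-2-one (C-3 epimers) | I/C=C(C)/[C@H]1C[C@@H](O)C(C)C(=O)O1 | intermediate
19 | (4R,6R)-6-[(1E)-1-iodoprop-1-en-2-yl]-3-methyl-4-(triethylsilyloxy)oxan-2-one (C-3 epimers) | I/C=C(C)/[C@H]1C[C@@H](O[Si](CC)(CC)CC)C(C)C(=O)O1 | intermediate
20 | iodo[(3Z)-5-methoxy-3-methyl-5-oxopent-3-en-1-yl]zinc | COC(=O)/C=C(C)\CC[Zn]I | intermediate
21 | methyl (2Z,6E)-3-methyl-7-[(2R,4R)-5-methyl-6-oxo-4-(triethylsilyloxy)oxan-2-yl]octa-2,6-dienoate | COC(=O)/C=C(C)\CC/C=C(C)/[C@H]1C[C@@H](O[Si](CC)(CC)CC)C(C)C(=O)O1 | intermediate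
22 | (2Z,6E)-3-methyl-7-[(2R,4R)-5-methyl-6-oxo-4-(triethylsilyloxy)oxan-2-yl]octa-2,6-dienoic acid | OC(=O)/C=C(C)\CC/C=C(C)/[C@H]1C[C@@H](O[Si](CC)(CC)CC)C(C)C(=O)O1 | intermediate
23 | (2Z,6E)-3-methyl-7-[(2R,4R)-5-methyl-6-oxo-4-(triethylsilyloxy)oxan-2-yl]octa-2,6-dienoyl chloride | ClC(=O)/C=C(C)\CC/C=C(C)/[C@H]1C[C@@H](O[Si](CC)(CC)CC)C(C)C(=O)O1 | intermediate
24 | vinylketene, (3Z,6E)-3-methyl-7-[(2R,4R)-5-methyl-6-oxo-4-(triethylsilyloxy)oxan-2-yl]octa-1,3,6-trien-1-one | O=C=C/C(C)=C\C/C=C(C)/[C@H]1C[C@@H](O[Si](CC)(CC)CC)C(C)C(=O)O1 | intermediate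
25 | (1R,5S,7S)-2,7-dimethyl-7-[(2R,4R)-5-methyl-6-oxo-4-(triethylsilyloxy)oxan-2-yl]bicyclo[3.1.1]hept-2-en-6-one (lactone on the face of C7 anti to the C2=C3 bridge) | O=C1[C@H]2CC=C(C)[C@@H]1[C@@]2(C)[C@H]3C[C@@H](O[Si](CC)(CC)CC)C(C)C(=O)O3 | intermediate
26 | lithium aldolate of the cage (C2–OLi, C1–C2 bond, C15(=O)–O9 lactone, 11-OTES) | O=C4[C@]1(C)[C@]2(O[Li])[C@H]3CC=C(C)[C@@H]2[C@@]3(C)[C@H](O4)C[C@H]1O[Si](CC)(CC)CC | intermediate
27 | cage O-phenyl thionocarbonate (C2–OC(S)OPh, C15(=O)–O9 lactone, 11-OTES) | O=C4[C@]1(C)[C@]2(OC(=S)Oc5ccccc5)[C@H]3CC=C(C)[C@@H]2[C@@]3(C)[C@H](O4)C[C@H]1O[Si](CC)(CC)CC | intermediate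
28 | cage δ-lactone (C15(=O)–O9), 11-OTES, C4 = CH2, configuration as in target | O=C4[C@]1(C)[C@@H]2[C@H]3CC=C(C)[C@@H]2[C@@]3(C)[C@H](O4)C[C@H]1O[Si](CC)(CC)CC | intermediate
29 | 11-O-TES 9,15-diol of the tricyclic core (C4 = CH2) | OC[C@]1(C)[C@@H]2[C@H]3CC=C(C)[C@@H]2[C@@]3(C)[C@H](O)C[C@H]1O[Si](CC)(CC)CC | intermediate
30 | 9,11,15-triol of the tricyclic core (C4 = CH2) | OC[C@]1(C)[C@@H]2[C@H]3CC=C(C)[C@@H]2[C@@]3(C)[C@H](O)C[C@H]1O | intermediate
31 | angelic acid, (2Z)-2-methylbut-2-enoic acid | C/C=C(/C)C(=O)O | starting material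
32 | (2Z)-2-methylbut-2-enoic 2,4,6-trichlorobenzoic anhydride | C/C=C(/C)C(=O)OC(=O)c1c(Cl)cc(Cl)cc1Cl | intermediate
33 | 9,11,15-tri-O-angeloyl-4-deoxo compound | C/C=C(/C)C(=O)OC[C@]1(C)[C@@H]2[C@H]3CC=C(C)[C@@H]2[C@@]3(C)[C@H](OC(=O)/C(C)=C\C)C[C@H]1OC(=O)/C(C)=C\C | intermediate
34 | CNP0266467.1 (9,11,15-tri-O-angeloyl tricyclic enone) | C/C=C(/C)C(=O)OC[C@]1(C)[C@@H]2[C@H]3C(=O)C=C(C)[C@@H]2[C@@]3(C)[C@H](OC(=O)/C(C)=C\C)C[C@H]1OC(=O)/C(C)=C\C | target

**Step count**
Total: 23 steps. Longest linear sequence: 15 steps (6, 7, 10–20, 22, 23; the branch 8, 9, 10–20, 22, 23 is equally long).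

**Steps most likely to fail**

Step 16 (vinylketene [2+2]: yield and alkene-face selectivity, which rests only on the C9 stereocentre). An inside-alkoxy analysis predicts the opposite face, so the wrong diastereomer may well predominate. The fallback sets out from acid 22 and returns at ketone 25. The acid is coupled (EDCI, HOBt) with (2R,5R)-2,5-dimethylpyrrolidine to give the (2R,5R)-2,5-dimethylpyrrolidine amide of 22 F1. Tf2O and 2,6-di-tert-butyl-4-methylpyridine in ClCH2CH2Cl (25→80 °C) convert it into a vinylketeniminium salt, which is more electrophilic than the ketene and whose face selection is controlled by the C2-symmetric auxiliary (its enantiomer is chosen to match). Cyclisation gives the bicyclic cyclobutaniminium triflate F2, and aqueous NaHCO3 hydrolysis returns 25.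

Step 17 (cage aldol: β-silyloxy elimination from the lactone enolate, or retro-aldol before trapping). The fallback sets out from 25 and returns at 27. The enolate is trapped as it forms (LiHMDS with TMSCl present, −78 °C) as the silyl ketene acetal of 25 F3. NBS (THF, −78 °C) gives the α-bromo lactone F4. A SmI2-mediated intramolecular Reformatsky reaction (THF, −78 °C), in which the samarium(III) chelate holds the aldolate, gives the cage tertiary alcohol F5. Thioacylation (PhOC(S)Cl, DMAP, MeCN) then gives 27.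

Step 22 (triple angeloylation: two neopentyl secondary alcohols, risk of tiglate formation). The fallback sets out from triol 30 and returns at 33. All three hydroxyls are acylated with the unhindered 2-[bis(2,2,2-trifluoroethoxy)phosphoryl]propanoic acid (DCC, DMAP) to give the tris(phosphonopropionate) of 30 F6. A threefold Still–Gennari olefination with acetaldehyde (KHMDS, 18-crown-6, THF, −78 °C) then builds the (Z)-2-methylbut-2-enoates in place.

**Further compounds**
F1 | step 16 | (2R,5R)-2,5-dimethylpyrrolidine amide of 22 | O=C(/C=C(C)\CC/C=C(C)/[C@H]1C[C@@H](O[Si](CC)(CC)CC)C(C)C(=O)O1)N2[C@H](C)CC[C@H]2C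
F2 | step 16 | bicyclic cyclobutaniminium triflate (iminium analogue of 25) | C[C@@H]1CC[C@@H](C)[N+]1=C2[C@H]3CC=C(C)[C@@H]2[C@@]3(C)[C@H]4C[C@@H](O[Si](CC)(CC)CC)C(C)C(=O)O4.[O-]S(=O)(=O)C(F)(F)F
F3 | step 17 | silyl ketene acetal of 25 | O=C1[C@H]2CC=C(C)[C@@H]1[C@@]2(C)[C@H]3C[C@@H](O[Si](CC)(CC)CC)C(C)=C(O[Si](C)(C)C)O3
F4 | step 17 | α-bromo lactone (C1 epimers) | O=C1[C@H]2CC=C(C)[C@@H]1[C@@]2(C)[C@H]3C[C@@H](O[Si](CC)(CC)CC)C(C)(Br)C(=O)O3
F5 | step 17 | cage tertiary alcohol (C2–OH) | O=C4[C@]1(C)[C@]2(O)[C@H]3CC=C(C)[C@@H]2[C@@]3(C)[C@H](O4)C[C@H]1O[Si](CC)(CC)CC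
F6 | step 22 | tris(phosphonopropionate) of 30 | CC(C(=O)OC[C@]1(C)[C@@H]2[C@H]3CC=C(C)[C@@H]2[C@@]3(C)[C@H](OC(=O)C(C)P(=O)(OCC(F)(F)F)OCC(F)(F)F)C[C@H]1OC(=O)C(C)P(=O)(OCC(F)(F)F)OCC(F)(F)F)P(=O)(OCC(F)(F)F)OCC(F)(F)F
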